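**Plan**
- The quinone ring is numbered C1 and C4 (carbonyl), C2 and C5 (hydroxyl), C3 (methyl), C6 (henicosyl). The retrosynthesis first removes the oxygens at C1 and C5, giving 5-henicosyl-2-methylresorcinol, and then puts a methoxycarbonyl group back on C5.
- Enabling feature: C6 is the former carbonyl carbon of a docosanoyl unit, and the C2 and C4 oxygens stand 1,3 to each other across the C3 methyl. The ring is therefore a folded C-methyl tetraketide, and its C5–C6 bond is an aldol bond.
- The ring is cut at C5–C6 to a methyl 3,5,7-triketo ester, stored as a diketo-dioxinone. The chain is then cut at C1–C6 (Claisen acylation), C2–C3 (acetylation) and C3–CH3 (methylation).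
- Forward: 2,2,6-trimethyl-dioxinone is methylated, acetylated and joined to docosanoic acid (as its Weinreb amide). Thermolysis in methanol followed by carbonate-mediated aldol aromatisation closes the only ring. Decarboxylation and two oxidation stages then give the dihydroxyquinone.
- Stereochemistry: the target is achiral. The methyl-bearing carbon is a racemic stereocentre in the open-chain intermediates and disappears on aromatisation.

Key step: step 5

Remark: the β-dicarbonyl intermediates are drawn as keto forms but will exist largely as enols (the cyclic aldol also as a diastereomer mixture). This has no bearing on the route. The target is drawn as one of two degenerate hydroxyquinone tautomers.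

**Step 1**
Reactants: 1 2,2,6-trimethyl-4H-1,3-dioxin-4-one; 2 iodomethane
Product: 3 6-ethyl-2,2-dimethyl-4H-1,3-dioxin-4-one
Conditions: LiN(iPr)2 (1.05 equiv), THF/DMPU, −78 °C; then MeI, −78 → −30 °C
Reagents that add atoms: iodomethane (2), CI
Why: LiN(iPr)2 removes a proton from the 6-methyl group to give the lithium dienolate, which in the presence of DMPU should be C-methylated at the γ-carbon by iodomethane (vinylogous enolate alkylation).

**Step 2**
Reactants: 3 6-ethyl-2,2-dimethyl-4H-1,3-dioxin-4-one; 4 acetyl chloride
Product: 5 2,2-dimethyl-6-(3-oxobutan-2-yl)-4H-1,3-dioxin-4-one (racemic)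
Conditions: 3 (2 equiv), LiN(SiMe3)2 (2 equiv), THF, −78 °C; then AcCl (1 equiv), −78 °C; aq. NH4Cl
Reagents that add atoms: acetyl chloride (4), CC(=O)Cl
Why: The γ-dienolate of 3 should undergo a vinylogous Claisen-type C-acylation with acetyl chloride at the γ-carbon, the second equivalent of dienolate taking up the more acidic proton of the product; the new stereocentre is racemic and is erased later.

**Step 3**
Reactants: 6 docosanoic acid
Product: 8 N-methoxy-N-methyldocosanamide, via 1-docosanoylimidazole 7 (not isolated)
Conditions: 1,1'-carbonyldiimidazole, THF, 45 °C; then MeNH(OMe)·HCl, 45 °C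
Reagents that add atoms: N,O-dimethylhydroxylamine hydrochloride, CNOC.Cl
Why: Activation of the acid as its imidazolide followed by aminolysis is a standard Weinreb amide synthesis, and the saturated chain is inert to it.

**Step 4**
Reactants: 5 2,2-dimethyl-6-(3-oxobutan-2-yl)-4H-1,3-dioxin-4-one; 8 N-methoxy-N-methyldocosanamide
Product: 9 2,2-dimethyl-6-(3,5-dioxohexacosan-2-yl)-4H-1,3-dioxin-4-one
Conditions: 5 (1.5 equiv), LiN(iPr)2 (2.1 equiv per 5), THF, −78 → −40 °C; then 8 in THF, −40 → −10 °C; cold aq. HCl to pH 3; used without delay
Reagents that add atoms: none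
Why: Double deprotonation gives the 1,3-dianion of the vinylogous β-dicarbonyl system of 5, whose more reactive terminal (acetyl-methyl) carbanion should attack the Weinreb amide in a Claisen-type acylation, the chelated tetrahedral intermediate preventing over-addition.

**Step 5**
Reactants: 9 2,2-dimethyl-6-(3,5-dioxohexacosan-2-yl)-4H-1,3-dioxin-4-one
Product: 13 methyl 6-henicosyl-2,4-dihydroxy-3-methylbenzoate, via acylketene 10 (not isolated), via triketo ester 11 (not isolated), via cyclic aldol 12 (not isolated)
Conditions: MeOH (10 equiv), PhMe, 110 °C, sealed tube; then Cs2CO3 (2 equiv), MeOH/THF, rt; then HCl in MeOH, rt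
Reagents that add atoms: methanol, CO
Why: Heating opens the dioxinone by a retro-hetero-Diels–Alder loss of acetone to acylketene 10, which the large excess of methanol should capture as the 3,5,7-triketo ester 11 before the internal enol oxygen can close a 2-pyranone. Cs2CO3 then enolises the doubly activated positions of 11 reversibly, and the enolate of the ester-flanked methylene (future C5) adds to the chain-bearing ketone (future C6) to give 12, which loses water on acidification and tautomerises to the benzene ring of 13. The closest known reaction type is the biomimetic aldol aromatisation of diketo-dioxinones and 3,5,7-triketo esters to β-resorcylates, the laboratory version of the orsellinate and alkylresorcinol synthase fold. The single ring closes in the 6-(enolendo)-exo-trig mode; no stereocentre is created and the racemic methyl-bearing centre is erased. The step needs the C5-to-C6 aldol to prevail over Claisen closure of the C1 methylene onto the ester (which would give an acylphloroglucinol) and over O-cyclisation to pyranones; this does not rest on the ester-flanked methylene being the most acidic site (the diketone methylene is more acidic) but on the terminal ketone being a far better electrophile than the methyl ester toward a carbonate-generated enolate, on its being the only carbonyl that the ester-stabilised carbon can reach through a six-membered transition state, and on the irreversible aromatisation of 12 while the other enolate equilibria remain reversible. The base stage is run to completion before acid is added, so that no free triketone is left to cyclodehydrate to a 4-pyranone.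

**Step 6**
Reactants: 13 methyl 6-henicosyl-2,4-dihydroxy-3-methylbenzoate
Product: 15 5-henicosyl-2-methylbenzene-1,3-diol, via resorcylic acid 14 (not isolated)
Conditions: KOH, H2O/DMSO, 110 °C, Ar; then aq. HCl, 80 °C
Reagents that add atoms: none
Why: Hot aqueous KOH saponifies the hindered ester, and the resulting β-resorcylic acid, with hydroxyl groups ortho and para to the carboxyl, should undergo ready protodecarboxylation through ipso protonation.

**Step 7**
Reactants: 15 5-henicosyl-2-methylbenzene-1,3-diol
Product: 16 5-henicosyl-3-hydroxy-2-methylcyclohexa-2,5-diene-1,4-dione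
Conditions: (KSO3)2NO (2.5 equiv), KH2PO4, H2O/THF, Bu4NHSO4 (cat.), rt
Reagents that add atoms: potassium nitrosodisulfonate (KSO3)2NO, [K+].[K+].[O]N(S(=O)(=O)[O-])S(=O)(=O)[O-]
Why: In this Teuber oxidation one nitroxyl radical abstracts the phenolic hydrogen and a second delivers oxygen to the free position para to that hydroxyl, and because the two free ring positions of 15 are symmetry-equivalent a single hydroxy-para-quinone should form.

**Step 8**
Reactants: 16 5-henicosyl-3-hydroxy-2-methylcyclohexa-2,5-diene-1,4-dione
Product: 18 3-henicosyl-6-methylbenzene-1,2,4,5-tetrayl tetraacetate, via acetoxyquinone 17 (not isolated)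
Conditions: Ac2O, conc. H2SO4 (cat.), rt → 45 °C
Reagents that add atoms: acetic anhydride, CC(=O)OC(C)=O
Why: In this Thiele–Winter acetoxylation the acidic hydroxyl is O-acetylated first, and acid-catalysed conjugate addition of acetate to the only unsubstituted quinone carbon followed by enolisation and peracetylation should give the tetraacetate.

**Step 9**
Reactants: 18 3-henicosyl-6-methylbenzene-1,2,4,5-tetrayl tetraacetate
Product: 20 2-henicosyl-3,6-dihydroxy-5-methylcyclohexa-2,5-diene-1,4-dione (2,5-dihydroxy-3-henicosyl-6-methyl-1,4-benzoquinone, CNP0276130.0), via tetrahydroxybenzene 19 (not isolated)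
Conditions: 2 M NaOH, THF, air, rt; then aq. HCl
Reagents that add atoms: none
Why: Saponification of the four aryl acetates frees an electron-rich 1,2,4,5-tetrahydroxybenzene that should be oxidised spontaneously by air (autoxidation of a hydroquinone) to the 2,5-dihydroxy-1,4-benzoquinone, which is stable as its vinylogous carboxylate dianion until acidification.

**Compound list**
1 | 2,2,6-trimethyl-4H-1,3-dioxin-4-one | CC1=CC(=O)OC(C)(C)O1 | starting material
2 | iodomethane | CI | starting material
3 | 6-ethyl-2,2-dimethyl-4H-1,3-dioxin-4-one | CCC1=CC(=O)OC(C)(C)O1 | intermediate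
4 | acetyl chloride | CC(=O)Cl | starting material
5 | 2,2-dimethyl-6-(3-oxobutan-2-yl)-4H-1,3-dioxin-4-one (racemic) | CC(=O)C(C)C1=CC(=O)OC(C)(C)O1 | intermediate
6 | docosanoic acid | CCCCCCCCCCCCCCCCCCCCCC(=O)O | starting material
7 | 1-docosanoylimidazole | CCCCCCCCCCCCCCCCCCCCCC(=O)n1ccnc1 | intermediate (not isolated)
8 | N-methoxy-N-methyldocosanamide | CCCCCCCCCCCCCCCCCCCCCC(=O)N(C)OC | intermediate
9 | 2,2-dimethyl-6-(3,5-dioxohexacosan-2-yl)-4H-1,3-dioxin-4-one (racemic) | CCCCCCCCCCCCCCCCCCCCCC(=O)CC(=O)C(C)C1=CC(=O)OC(C)(C)O1 | intermediate
10 | 4-methyloctacos-1-ene-1,3,5,7-tetrone (acylketene) | CCCCCCCCCCCCCCCCCCCCCC(=O)CC(=O)C(C)C(=O)C=C=O | intermediate (not isolated)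
11 | methyl 4-methyl-3,5,7-trioxooctacosanoate (triketo ester) | CCCCCCCCCCCCCCCCCCCCCC(=O)CC(=O)C(C)C(=O)CC(=O)OC | intermediate (not isolated)
12 | methyl 2-henicosyl-2-hydroxy-5-methyl-4,6-dioxocyclohexane-1-carboxylate (cyclic aldol, stereoisomer mixture) | CCCCCCCCCCCCCCCCCCCCCC1(O)CC(=O)C(C)C(=O)C1C(=O)OC | intermediate (not isolated)
13 | methyl 6-henicosyl-2,4-dihydroxy-3-methylbenzoate | CCCCCCCCCCCCCCCCCCCCCc1cc(O)c(C)c(O)c1C(=O)OC | intermediate
14 | 6-henicosyl-2,4-dihydroxy-3-methylbenzoic acid | CCCCCCCCCCCCCCCCCCCCCc1cc(O)c(C)c(O)c1C(=O)O | intermediate (not isolated)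
15 | 5-henicosyl-2-methylbenzene-1,3-diol | CCCCCCCCCCCCCCCCCCCCCc1cc(O)c(C)c(O)c1 | intermediate
16 | 5-henicosyl-3-hydroxy-2-methylcyclohexa-2,5-diene-1,4-dione | CCCCCCCCCCCCCCCCCCCCCC1=CC(=O)C(C)=C(O)C1=O | intermediate
17 | 5-henicosyl-2-methyl-3,6-dioxocyclohexa-1,4-dien-1-yl acetate (acetoxyquinone) | CCCCCCCCCCCCCCCCCCCCCC1=CC(=O)C(C)=C(OC(C)=O)C1=O | intermediate (not isolated)
18 | 3-henicosyl-6-methylbenzene-1,2,4,5-tetrayl tetraacetate | CCCCCCCCCCCCCCCCCCCCCc1c(OC(C)=O)c(OC(C)=O)c(C)c(OC(C)=O)c1OC(C)=O | intermediate
19 | 3-henicosyl-6-methylbenzene-1,2,4,5-tetrol | CCCCCCCCCCCCCCCCCCCCCc1c(O)c(O)c(C)c(O)c1O | intermediate (not isolated)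
20 | 2-henicosyl-3,6-dihydroxy-5-methylcyclohexa-2,5-diene-1,4-dione | CCCCCCCCCCCCCCCCCCCCCC1=C(O)C(=O)C(C)=C(O)C1=O | target

**Step count and risks**
Total step count: 9.
Longest linear sequence: 8 steps (steps 1, 2 and 4 to 9 from compound 1; step 3 is a one-step side branch from 6).

Steps most likely to fail:

Step 4. Addition of the dianion to a long-chain amide that dissolves poorly at low temperature may be slow, so that proton transfer and decay of the dianion take over, and some O-acylation is possible. The fallback sets out from 3 and comes back at 9. The lithium dienolate of 3 (LiN(SiMe3)2, THF, −78 °C) would be acylated with allyl 3-chloro-3-oxopropanoate to give allyl 4-(2,2-dimethyl-4-oxo-4H-1,3-dioxin-6-yl)-3-oxopentanoate F1. Soft enolisation of its β-keto ester unit with MgCl2 and pyridine in CH2Cl2 (0 °C to rt) and C-acylation with commercial docosanoyl chloride would give allyl 2-[2-(2,2-dimethyl-4-oxo-4H-1,3-dioxin-6-yl)propanoyl]-3-oxotetracosanoate F2. Catalytic Pd(PPh3)4 with morpholine in THF would then remove the allyl group, and the freed β-keto acid would decarboxylate to 9. The long chain is thus introduced at ambient temperature without a dianion.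

Step 5. Ring closure of the acylketene through its enol oxygen may compete with methanol capture, methoxide may cleave the triketo ester by retro-Claisen fragmentation, and acid added before the aldol is complete would cyclodehydrate the triketone. The fallback sets out from 9 and comes back at 15. Without thermolysis, Et3N in CH2Cl2 at rt followed by brief HCl in MeOH would aromatise 9 with the dioxinone ring intact. The same C5–C6 aldol bond forms, with the dioxinone α-carbon as the vinylogous nucleophile, to give 5-henicosyl-7-hydroxy-2,2,8-trimethyl-4H-benzo[d][1,3]dioxin-4-one F3. Hot aqueous KOH in DMSO would open the acetonide lactone, and the acid 14 so formed would decarboxylate to 15.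

Step 8. Conjugate addition of acetate to the last free quinone carbon, which lies next to the long chain, may be sluggish, with acid-induced decomposition of the quinone taking over. The fallback sets out from 16 and comes back at 20. Benzylamine in EtOH under air would add to the free quinone carbon, and the adduct would be reoxidised by air to 2-(benzylamino)-3-henicosyl-5-hydroxy-6-methylcyclohexa-2,5-diene-1,4-dione F4. Hydrolysis of this vinylogous amide in hot aqueous H2SO4/AcOH would give 20 directly.

**Further compounds**
F1 | step 4 | allyl 4-(2,2-dimethyl-4-oxo-4H-1,3-dioxin-6-yl)-3-oxopentanoate | C=CCOC(=O)CC(=O)C(C)C1=CC(=O)OC(C)(C)O1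
F2 | step 4 | allyl 2-[2-(2,2-dimethyl-4-oxo-4H-1,3-dioxin-6-yl)propanoyl]-3-oxotetracosanoate | CCCCCCCCCCCCCCCCCCCCCC(=O)C(C(=O)OCC=C)C(=O)C(C)C1=CC(=O)OC(C)(C)O1
F3 | step 5 | 5-henicosyl-7-hydroxy-2,2,8-trimethyl-4H-benzo[d][1,3]dioxin-4-one | CCCCCCCCCCCCCCCCCCCCCc1cc(O)c(C)c2OC(C)(C)OC(=O)c12
F4 | step 8 | 2-(benzylamino)-3-henicosyl-5-hydroxy-6-methylcyclohexa-2,5-diene-1,4-dione | CCCCCCCCCCCCCCCCCCCCCC1=C(NCc2ccccc2)C(=O)C(C)=C(O)C1=O
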